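**Plan**

1. Retrosynthesis: first the two ester C–O bonds (3‑O‑propanoyl, 8‑O‑acetyl) and the C3–H/C8–H bonds, back to a 3,8‑dioxo stage; then the C7–C11 bond (acrylate from methyl (E)‑3‑nitroacrylate); then the C9 methylene is excised from ring B (C5–C6–C7–C8–C9–C10), leaving a cyclopentanone; last C4=C5 and C1–C10 (aldol, Michael) to 2‑methylcyclopentane‑1,3‑dione and ethyl vinyl ketone.
2. Forward: ring A and a five‑membered precursor of ring B are assembled first (Michael addition, amino‑acid‑mediated aldol condensation to a hydrindenedione); ring B then gains its sixth atom by insertion of one carbon between C8 and C10; side chain and ester oxygens follow.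
3. Enabling feature: in ring B the oxygen‑bearing C8 is β to the quaternary C10 (C10–C9–C8) and 1,4 to C5, a pattern no Robinson annulation of a 1,3‑dione gives; without C9, C5 and C8 are the two carbonyl carbons of 2‑methylcyclopentane‑1,3‑dione, and C10 is the substituted, migration‑prone α‑carbon of the C8 ketone.
4. Stereochemistry: C10 comes from the L‑phenylalanine‑mediated desymmetrising aldol; C7 (equilibration to equatorial), C8 (hydride anti to the axial C10 methyl) and C3 (axial hydride delivery to the enone) are relayed from C10 by substrate control.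
5. Temporary group: a 1,3‑dithiane on the C3 carbonyl (steps 3–10) keeps C8 the only reactive carbonyl.

Key step: step 5

Remark: eudesmane numbering is used for all bicyclic compounds (ring A = C1–C5, C10; ring B = C5–C10; C11–C13 acrylate; C14 on C10; C15 on C4), also for the hydrindanes, which lack C9.
Remark: methyl glyoxylate is taken as commercially available; L‑phenylalanine is used in about stoichiometric amount but is not consumed.

**Route**

Step 1
Reactants: 1 2-methylcyclopentane-1,3-dione; 2 ethyl vinyl ketone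
Product: 3 2-methyl-2-(3-oxopentyl)cyclopentane-1,3-dione
Conditions: AcOH (cat.), H2O, 75 °C
Reagents that add atoms: none
Why: Michael addition of the acidic cyclic 1,3-dione to the enone gives the 2,2-disubstituted dione without aldol follow-up under these mild conditions; the new quaternary carbon is prochiral, so no stereocentre is set.

Step 2
Reactants: 3 2-methyl-2-(3-oxopentyl)cyclopentane-1,3-dione
Product: 5 (S)-4,7a-dimethyl-2,3,7,7a-tetrahydro-1H-indene-1,5(6H)-dione, via bicyclic ketol 4 (not isolated)
Conditions: L-phenylalanine (1.0 equiv), 1 M aq. HClO4 (0.5 equiv), MeCN, reflux; recrystallisation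
Reagents that add atoms: none
Why: Hajos–Parrish–Eder–Sauer–Wiechert reaction, in which the L-amino acid enamine of the side-chain ketone attacks one of the two enantiotopic ring carbonyls in a hydrogen-bonded chair-like transition state, setting the quaternary carbon (C10) in the S series known for L-amino acids (β-methyl in the eudesmane drawing), and acid then dehydrates ketol 4 to the enone; recrystallisation should raise the optical purity.

Step 3
Reactants: 5 (S)-4,7a-dimethyl-2,3,7,7a-tetrahydro-1H-indene-1,5(6H)-dione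
Product: 6 (S)-4,7a-dimethyl-2,3,7,7a-tetrahydro-1H-indene-1,5(6H)-dione 5-(propane-1,3-diyl dithioacetal)
Conditions: propane-1,3-dithiol (1.05 equiv), BF3·OEt2 (0.3 equiv), MeOH, 0 °C → rt
Reagents that add atoms: propane-1,3-dithiol, SCCCS
Why: acid-catalysed thioacetalisation is selective for the conjugated C3 carbonyl over the neopentyl cyclopentanone C8=O, as with 3-oxo-Δ4/17-oxo steroids and the Wieland–Miescher ketone, and leaves the Δ4 double bond in place; the dithiane is the temporary group for steps 4, 5, 8 and 9.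

Step 4
Reactants: 6 (S)-hydrindenedione 5-dithiane; 7 dibromomethane
Product: 8 (1S,7aS)-1-(dibromomethyl)-1-hydroxy-4,7a-dimethyl-1,2,3,6,7,7a-hexahydro-5H-inden-5-one 5-(propane-1,3-diyl dithioacetal)
Conditions: CH2Br2 (1.5 equiv), LiTMP (1.4 equiv), THF, −78 °C; AcOH, −78 °C
Reagents that add atoms: none
Why: dibromomethyllithium, formed in situ by deprotonation of CH2Br2, adds 1,2 to the only carbonyl group (as dihalomethyllithiums do with 17-oxo steroids) from the α face opposite the angular methyl, giving the carbinol with OH cis to that methyl; this centre is temporary and disappears in step 5.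

Step 5
Reactants: 8 dibromomethyl carbinol
Product: 11 (R)-1,4a-dimethyl-4,4a,7,8-tetrahydronaphthalene-2,6(3H,5H)-dione 2-(propane-1,3-diyl dithioacetal), via dilithio β-oxido carbenoid 9 (not isolated), via lithium enolate 10 (not isolated)
Conditions: n-BuLi (2.2 equiv), THF, −95 → −78 °C, then 0 °C; H2O
Reagents that add atoms: none
Why: n-BuLi deprotonates the carbinol and exchanges one bromine, giving the dilithio β-oxido carbenoid 9; on warming, the C8–C10 σ-bond anti to the leaving bromide shifts to the electron-poor carbenoid carbon with loss of LiBr (1,2-shift of the semipinacol type), so that this carbon becomes C9 between C10 and C8 and the cyclohexanone is released as its lithium enolate 10, protonated on work-up. The closest known reaction type is the Nozaki–Yamamoto ring enlargement of cyclic ketones through their dibromomethyllithium adducts (β-oxido carbenoid rearrangement). No ring is closed by cyclisation: ring B reaches its six-membered size by one-carbon enlargement of the cyclopentanone (C9–C10 bond made, C8–C10 bond broken), while ring A is untouched. No new stereocentre is formed; C10 migrates with retention, so the configuration from step 2 is carried over, and the temporary carbinol and carbenoid centres disappear. The step needs migration of the quaternary C10 and not of the C7 methylene, which is secured by the preference of this rearrangement for the more substituted, more electron-rich α-carbon. Chemoselectivity is secured by the dithiane, which leaves C8 as the only carbonyl group and offers no acidic C–H to the alkyllithium.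

Step 6
Reactants: 12 methyl glyoxylate; 13 nitromethane
Product: 14 methyl 2-hydroxy-3-nitropropanoate (racemic)
Conditions: Et3N (5 mol %), MeNO2 (excess), 0 °C → rt
Reagents that add atoms: none
Why: base-catalysed Henry (nitroaldol) addition of nitromethane to the highly electrophilic glyoxylate aldehyde; the racemic carbinol centre is removed in step 7.

Step 7
Reactants: 14 methyl 2-hydroxy-3-nitropropanoate
Product: 16 methyl (E)-3-nitroacrylate, via mesylate 15 (not isolated)
Conditions: MsCl (1.1 equiv), Et3N (2.2 equiv), CH2Cl2, −20 °C; used freshly prepared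
Reagents that add atoms: none
Why: mesylation of the secondary alcohol and E1cB elimination through the acidic α-nitro C–H give the thermodynamically favoured (E)-β-nitroacrylate, a known dehydration route to this class of reagent.

Step 8
Reactants: 11 ring-enlarged ketone; 16 methyl (E)-3-nitroacrylate
Product: 19 methyl (7R,10R)-8-oxo-3,3-(propane-1,3-diyldithio)eudesma-4,11(13)-dien-12-oate, via pyrrolidine enamine 17 (not isolated), via nitro keto ester 18 (not isolated)
Conditions: pyrrolidine (1.5 equiv), TsOH (cat.), PhH, reflux (−H2O); 16 (1.1 equiv), MeCN, −40 → 0 °C; aq. AcOH/NaOAc; DBU (1.05 equiv), CH2Cl2, 0 °C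
Reagents that add atoms: none
Why: Stork enamine Michael addition in which the enamine reacts through C7, remote from the neopentyl C9, at the carbon β to the nitro group of the nitroacrylate (McMurry's α-methylene ester synthon), after which hydrolysis and E1cB loss of nitrous acid unveil the acrylate and the enolisable C7 equilibrates to the equatorial 7β side chain (7R) of the ring-B chair whose axial position at C10 holds the methyl group.

Step 9
Reactants: 19 keto acrylate
Product: 21 methyl (7R,8R,10R)-8β-acetoxy-3,3-(propane-1,3-diyldithio)eudesma-4,11(13)-dien-12-oate, via aluminium alkoxide 20 (not isolated)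
Conditions: LiAlH(OtBu)3 (1.3 equiv), THF, −78 → −40 °C; then Ac2O, pyridine, DMAP (cat.), −78 → 0 °C
Reagents that add atoms: acetic anhydride, CC(=O)OC(C)=O
Why: the bulky, ester-tolerant hydride reduces the only ketone by equatorial attack from the α face, because axial approach is blocked by the syn-axial C10 methyl (as in the reduction of 2- and 6-oxo steroids), giving the axial 8β-alkoxide (8R) cis to the side chain, and acetylation of this alkoxide in the same flask (one-pot reduction–acylation) is meant to trap it before it can lactonise onto the cis ester.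

Step 10
Reactants: 21 acetoxy dithiane
Product: 22 methyl (7R,8R,10R)-8β-acetoxy-3-oxoeudesma-4,11(13)-dien-12-oate
Conditions: PhI(OCOCF3)2 (1.5 equiv), MeCN/H2O (9:1), 0 °C
Reagents that add atoms: water, O
Why: oxidative dethioacetalisation with a hypervalent iodine reagent (Stork–Zhao conditions) activates sulfur and lets water hydrolyse the dithiane to the enone under conditions that spare the acetate, the acrylate and the tetrasubstituted alkene.

Step 11
Reactants: 22 enone acetate
Product: 23 methyl (3S,7R,8R,10R)-8β-acetoxy-3β-hydroxyeudesma-4,11(13)-dien-12-oate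
Conditions: NaBH4, CeCl3·7H2O, MeOH, −78 °C
Reagents that add atoms: none
Why: Luche reduction gives 1,2-reduction of the enone without touching the acrylate or the acetate, and hydride is delivered axially from the α face of the half-chair ring A, anti to the angular methyl as in 3-oxo-Δ4 steroids, giving the pseudo-equatorial 3β-alcohol (3S).

Step 12
Reactants: 23 allylic alcohol
Product: 24 methyl (3S,7R,8R,10R)-8β-acetoxy-3β-propanoyloxyeudesma-4,11(13)-dien-12-oate (CNP0198123.1)
Conditions: (EtCO)2O, pyridine, DMAP (cat.), CH2Cl2, 0 °C → rt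
Reagents that add atoms: propionic anhydride, CCC(=O)OC(=O)CC
Why: DMAP-catalysed acylation of the unhindered allylic secondary alcohol with retention at C3; no stereocentre is touched.

**Compound list**

1 | 2-methylcyclopentane-1,3-dione | CC1C(=O)CCC1=O | starting material
2 | ethyl vinyl ketone (pent-1-en-3-one) | CCC(=O)C=C | starting material
3 | 2-methyl-2-(3-oxopentyl)cyclopentane-1,3-dione | CCC(=O)CCC1(C)C(=O)CCC1=O | intermediate
4 | (3aS,7aS)-3a-hydroxy-4,7a-dimethylhexahydro-1H-indene-1,5(4H)-dione, cis-fused ketol, C4 unassigned | O=C1CC[C@]2(C)C(=O)CC[C@]2(O)C1C | intermediate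
5 | (S)-4,7a-dimethyl-2,3,7,7a-tetrahydro-1H-indene-1,5(6H)-dione | O=C1CC[C@]2(C)C(=O)CCC2=C1C | intermediate
6 | (S)-4,7a-dimethyl-2,3,7,7a-tetrahydro-1H-indene-1,5(6H)-dione 5-(propane-1,3-diyl dithioacetal) | S1CCCSC12CC[C@]3(C)C(=O)CCC3=C2C | intermediate
7 | dibromomethane | BrCBr | starting material
8 | (1S,7aS)-1-(dibromomethyl)-1-hydroxy-4,7a-dimethyl-1,2,3,6,7,7a-hexahydro-5H-inden-5-one 5-(propane-1,3-diyl dithioacetal), OH cis to the angular methyl | S1CCCSC12CC[C@]3(C)[C@](O)(C(Br)Br)CCC3=C2C | intermediate
9 | dilithio β-oxido carbenoid of 8 (O–Li, C(Li)Br) | S1CCCSC12CC[C@]3(C)[C@](O[Li])(C([Li])Br)CCC3=C2C | intermediate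
10 | lithium Δ8(9)-enolate of 11 | S1CCCSC12CC[C@]3(C)C=C(O[Li])CCC3=C2C | intermediate
11 | (R)-1,4a-dimethyl-4,4a,7,8-tetrahydronaphthalene-2,6(3H,5H)-dione 2-(propane-1,3-diyl dithioacetal) [(10R)-3,3-(propane-1,3-diyldithio)-11,12,13-trinoreudesm-4-en-8-one] | S1CCCSC12CC[C@]3(C)CC(=O)CCC3=C2C | intermediate
12 | methyl glyoxylate | O=CC(=O)OC | starting material
13 | nitromethane | C[N+](=O)[O-] | starting material
14 | methyl 2-hydroxy-3-nitropropanoate (racemic) | COC(=O)C(O)C[N+](=O)[O-] | intermediate
15 | methyl 2-(methylsulfonyloxy)-3-nitropropanoate | COC(=O)C(OS(C)(=O)=O)C[N+](=O)[O-] | intermediate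
16 | methyl (E)-3-nitroacrylate | COC(=O)/C=C/[N+](=O)[O-] | intermediate
17 | 8-(pyrrolidin-1-yl) Δ7-enamine of 11 | S1CCCSC12CC[C@]3(C)CC(N4CCCC4)=CCC3=C2C | intermediate
18 | methyl 13-nitro-8-oxo-3,3-(propane-1,3-diyldithio)eudesm-4-en-12-oate (C7/C11 mixture) | S1CCCSC12CC[C@]3(C)CC(=O)C(C(C[N+](=O)[O-])C(=O)OC)CC3=C2C | intermediate
19 | methyl (7R,10R)-8-oxo-3,3-(propane-1,3-diyldithio)eudesma-4,11(13)-dien-12-oate | S1CCCSC12CC[C@]3(C)CC(=O)[C@@H](C(=C)C(=O)OC)CC3=C2C | intermediate
20 | lithium tri-tert-butoxy(8β-alkoxy)aluminate of reduced 19 | S1CCCSC12CC[C@]3(C)C[C@@H](O[Al-](OC(C)(C)C)(OC(C)(C)C)OC(C)(C)C)[C@@H](C(=C)C(=O)OC)CC3=C2C.[Li+] | intermediate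
21 | methyl (7R,8R,10R)-8β-acetoxy-3,3-(propane-1,3-diyldithio)eudesma-4,11(13)-dien-12-oate | S1CCCSC12CC[C@]3(C)C[C@@H](OC(C)=O)[C@@H](C(=C)C(=O)OC)CC3=C2C | intermediate
22 | methyl (7R,8R,10R)-8β-acetoxy-3-oxoeudesma-4,11(13)-dien-12-oate | O=C1CC[C@]2(C)C[C@@H](OC(C)=O)[C@@H](C(=C)C(=O)OC)CC2=C1C | intermediate
23 | methyl (3S,7R,8R,10R)-8β-acetoxy-3β-hydroxyeudesma-4,11(13)-dien-12-oate | O[C@H]1CC[C@]2(C)C[C@@H](OC(C)=O)[C@@H](C(=C)C(=O)OC)CC2=C1C | intermediate
24 | methyl (3S,7R,8R,10R)-8β-acetoxy-3β-propanoyloxyeudesma-4,11(13)-dien-12-oate | CCC(=O)O[C@H]1CC[C@]2(C)C[C@@H](OC(C)=O)[C@@H](C(=C)C(=O)OC)CC2=C1C | target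

**Step count**

Total: 12 steps (steps 6–7 are a two-step side branch to reagent 16). Longest linear sequence: 10 steps (1–5, 8–12).

**Steps most likely to fail**

1. Step 5. The 1,2-shift may take the wrong course (C7 migrating instead of the hindered quaternary C10), or the carbenoid may decay without migration. Fallback, from 6 back to 11: bromomethyllithium (CH2Br2, n-BuLi, THF, −78 °C, cold AcOH quench) is added to 6 to give the bromohydrin (1S,7aS)-1-(bromomethyl)-1-hydroxy-4,7a-dimethyl-1,2,3,6,7,7a-hexahydro-5H-inden-5-one 5-(propane-1,3-diyl dithioacetal) F1. With i-PrMgCl this gives its chloromagnesium alkoxide F2, which on heating in benzene should undergo the Tiffeneau/Sisti magnesium halohydrin (semipinacol) rearrangement. In that cation-like, magnesium-assisted loss of bromide the more substituted C10 is the expected migrating group, and the product is 11.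

2. Step 9. The C8 metal alkoxide may lactonise onto the cis acrylate ester before it is acetylated, facial selectivity may be incomplete, or hydride may add to the acrylate. Fallback, from 11 back to 21, with the ester as a temporary bulky group: tert-butyl acrylate is nitro-iodinated (N2O4, I2) to tert-butyl 2-iodo-3-nitropropanoate F3 and eliminated with NaOAc to tert-butyl (E)-3-nitroacrylate F4. Enamine 17 is combined with it as in step 8 to give, through the tert-butyl nitro keto ester F5, tert-butyl (7R,10R)-8-oxo-3,3-(propane-1,3-diyldithio)eudesma-4,11(13)-dien-12-oate F6. Reduction with NaBH4/CeCl3 in MeOH at −78 °C should give the tert-butyl 8β-hydroxy ester F7, whose ester resists lactonisation; Ac2O/DMAP then gives the tert-butyl 8β-acetoxy ester F8. TFA in CH2Cl2 (no allylic ester is present yet, the dithiane is stable) frees (7R,8R,10R)-8β-acetoxy-3,3-(propane-1,3-diyldithio)eudesma-4,11(13)-dien-12-oic acid F9, and TMSCHN2 gives 21.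

3. Step 8. Regiocontrol may be lost in the enamine alkylation (attack through C9), the nitroalkene may oligomerise, or the acrylate double bond may move into conjugation with the C8 ketone during the elimination. Fallback, from 11 back to 22, building the acrylate only after C8 is fixed: enamine 17 is C-alkylated with allyl bromide and hydrolysed to the 7β-allyl ketone (10R)-7β-(prop-2-enyl)-3,3-(propane-1,3-diyldithio)-11,12,13-trinoreudesm-4-en-8-one F10. L-Selectride (usable here, no acrylate present) should give the 8β-alcohol F11, and Ac2O/DMAP the 8β-acetate F12. PIFA in aqueous MeCN removes the dithiane to give the 7β-allyl-8β-acetoxy enone F13. OsO4 (cat.)/NaIO4/2,6-lutidine cleaves the terminal alkene to (8β-acetoxy-3-oxo-11,12,13-trinoreudesm-4-en-7β-yl)acetaldehyde F14. Eschenmoser's salt/Et3N α-methylenates it through the Mannich base F15 to 8β-acetoxy-3-oxoeudesma-4,11(13)-dien-12-al F16. Pinnick oxidation gives 8β-acetoxy-3-oxoeudesma-4,11(13)-dien-12-oic acid F17, and TMSCHN2 gives 22.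

**Further compounds**

F1 | step 5 | (1S,7aS)-1-(bromomethyl)-1-hydroxy-4,7a-dimethyl-1,2,3,6,7,7a-hexahydro-5H-inden-5-one 5-(propane-1,3-diyl dithioacetal) | S1CCCSC12CC[C@]3(C)[C@](O)(CBr)CCC3=C2C
F2 | step 5 | chloromagnesium alkoxide of F1 | S1CCCSC12CC[C@]3(C)[C@](O[Mg]Cl)(CBr)CCC3=C2C
F3 | step 9 | tert-butyl 2-iodo-3-nitropropanoate | CC(C)(C)OC(=O)C(I)C[N+](=O)[O-]
F4 | step 9 | tert-butyl (E)-3-nitroacrylate | CC(C)(C)OC(=O)/C=C/[N+](=O)[O-]
F5 | step 9 | tert-butyl 13-nitro-8-oxo-3,3-(propane-1,3-diyldithio)eudesm-4-en-12-oate | S1CCCSC12CC[C@]3(C)CC(=O)C(C(C[N+](=O)[O-])C(=O)OC(C)(C)C)CC3=C2C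
F6 | step 9 | tert-butyl (7R,10R)-8-oxo-3,3-(propane-1,3-diyldithio)eudesma-4,11(13)-dien-12-oate | S1CCCSC12CC[C@]3(C)CC(=O)[C@@H](C(=C)C(=O)OC(C)(C)C)CC3=C2C
F7 | step 9 | tert-butyl (7R,8R,10R)-8β-hydroxy-3,3-(propane-1,3-diyldithio)eudesma-4,11(13)-dien-12-oate | S1CCCSC12CC[C@]3(C)C[C@@H](O)[C@@H](C(=C)C(=O)OC(C)(C)C)CC3=C2C
F8 | step 9 | tert-butyl (7R,8R,10R)-8β-acetoxy-3,3-(propane-1,3-diyldithio)eudesma-4,11(13)-dien-12-oate | S1CCCSC12CC[C@]3(C)C[C@@H](OC(C)=O)[C@@H](C(=C)C(=O)OC(C)(C)C)CC3=C2C
F9 | step 9 | (7R,8R,10R)-8β-acetoxy-3,3-(propane-1,3-diyldithio)eudesma-4,11(13)-dien-12-oic acid | S1CCCSC12CC[C@]3(C)C[C@@H](OC(C)=O)[C@@H](C(=C)C(=O)O)CC3=C2C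
F10 | step 8 | (10R)-7β-(prop-2-enyl)-3,3-(propane-1,3-diyldithio)-11,12,13-trinoreudesm-4-en-8-one | S1CCCSC12CC[C@]3(C)CC(=O)[C@@H](CC=C)CC3=C2C
F11 | step 8 | (10R)-7β-(prop-2-enyl)-3,3-(propane-1,3-diyldithio)-11,12,13-trinoreudesm-4-en-8β-ol | S1CCCSC12CC[C@]3(C)C[C@@H](O)[C@@H](CC=C)CC3=C2C
F12 | step 8 | (10R)-7β-(prop-2-enyl)-3,3-(propane-1,3-diyldithio)-11,12,13-trinoreudesm-4-en-8β-yl acetate | S1CCCSC12CC[C@]3(C)C[C@@H](OC(C)=O)[C@@H](CC=C)CC3=C2C
F13 | step 8 | (10R)-3-oxo-7β-(prop-2-enyl)-11,12,13-trinoreudesm-4-en-8β-yl acetate | O=C1CC[C@]2(C)C[C@@H](OC(C)=O)[C@@H](CC=C)CC2=C1C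
F14 | step 8 | (8β-acetoxy-3-oxo-11,12,13-trinoreudesm-4-en-7β-yl)acetaldehyde | O=C1CC[C@]2(C)C[C@@H](OC(C)=O)[C@@H](CC=O)CC2=C1C
F15 | step 8 | 8β-acetoxy-13-(dimethylamino)-3-oxoeudesm-4-en-12-al (Mannich base) | O=C1CC[C@]2(C)C[C@@H](OC(C)=O)[C@@H](C(CN(C)C)C=O)CC2=C1C
F16 | step 8 | 8β-acetoxy-3-oxoeudesma-4,11(13)-dien-12-al | O=C1CC[C@]2(C)C[C@@H](OC(C)=O)[C@@H](C(=C)C=O)CC2=C1C
F17 | step 8 | 8β-acetoxy-3-oxoeudesma-4,11(13)-dien-12-oic acid | O=C1CC[C@]2(C)C[C@@H](OC(C)=O)[C@@H](C(=C)C(=O)O)CC2=C1C
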